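At early times X binds the catalyst J while L is still being fed, and I ask where that start leads.

X 0.0020 M; L 5.00 mM (fed, over 20 s); J 40 µM; time 15 min; the fed solution adds 0.25 times the starting volume

    L + X.J ⇌ L.X.J (K1 = 18000 M⁻¹, k1 = 4100 M⁻¹ s⁻¹)
    D ⇌ J + G (K2 = 0.0014 M, k2 = 5.0 s⁻¹)
    L.X.J ⇌ D (K3 = 1.3, k3 = 110 s⁻¹)
    X + J ⇌ X.J (K4 = 400 M⁻¹, k4 = 3100 M⁻¹ s⁻¹)

1. the state of affairs at 15 min: stopped, and by what, or still going (L has run out first / all of X has reacted / forward and back rates have come level / no working catalyst is left / it is still moving)
2. share of the X used up at 15 min
3. G at 15 min, in percent of the X charged

- every charge counts on the volume at the start, and the solution that is fed holds the whole dose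
- the reaction counts as stopped when no species that holds the X changes by six tenths of a point or more over the second half of the time
- run time (flask): 15 min

Where can the flask stop? Adding the steps, the forms of the catalyst cancel and X + L ⇌ G remains. The product of the step constants is 13100 M⁻¹; I call it K, the overall constant: G over X times L when forward and back rates are level.

Which reagent stands in excess? The feed swells the volume 1.25 times, so the charges count as 1.60 mM of X and 4.00 mM of L, and L stands higher than X. If I count the X as turned into G, free L is about 2.40 mM, so K allows a ratio of G to X of 31.4. That leaves 3.08% of X, a conversion of 96.9%. The catalyst charge is 2.00% of the X charge, and X held on the catalyst is not G, so I put G between 94.9% and 96.9%.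

Is there time? The half-life of X by the forward run of step 4 alone, with J held at its charge, is 0.0932 min, much shorter than the run. This covers one step and ignores the way back, so my expectation of level rates by the end, which is thermodynamic rather than kinetic control, remains an estimate.

The forecast also says forward and back rates have come level, with conversion 97% (96.3% to 97.6%) and G 95.7% (94.8% to 96.5%), the flask ending “just short of complete rather than running out of X or L”.

In the simulation forward and back rates have come level, with conversion 97.0% and G 95.7%.

The flask stops short because G returns: with the backward run from J + G to D struck out, conversion reaches 100%. In this flask at 15.0 min, G over X reads 32.1, and K times the free L reads 32.1.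

A neighbour flask, otherwise the same, holds 0.0080 M of X, so L, at 0.625 equiv, is the limiting reagent there. After dilution X counts as 6.40 mM; if G takes up the L, K leaves 0.127 mM of free L and G at 60.5% of the X charged. The simulation of that neighbour flask gives 60.3%, with 2.9% of the L still unbound.

All constants stand for no real mixture; the flask was simulated.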